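The seven-membered ring (C1, C10, C9, C8, C7, C6, C5) is disconnected at C1–C10 and C7–C8 into an achiral 1-vinylcyclopentene (C7=C6–C5=C1) and a three-carbon vinylcarbenoid (C8–C9–C10). A chiral dirhodium catalyst cyclopropanates the vinyl group, and the cis-divinylcyclopropane then releases its strain in a Cope rearrangement that closes the ring and fixes the quaternary ring-fusion carbon C1 in one operation. The step exploits the fact that every oxygen on this ring (C6–O, the C8/C9 trans-diol) can descend from the 1,4-diene (C5=C6, C8=C9) that the rearrangement delivers; C1 then relays its configuration to C5, C6, C4, C8 and C9.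

Key step: step 4

Remark (labels): daucane numbering is used for atoms: C1 methyl-bearing ring-fusion carbon, C2/C3 cyclopentane CH2, C4 isopropyl carbinol carbon, C5 ring-fusion CH, C6 ester carbon, C7 CH2, C8 methyl carbinol carbon, C9 secondary carbinol carbon, C10 CH2; β is the face of the C1 methyl group.

Assumption: the sense of induction known for Rh2(DOSP)4 with aryl- and vinyldiazoacetates and monosubstituted alkenes is taken to hold for diene 3; if it proved opposite, the commercial antipodal catalyst would be used in the same way.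

Step 1
Reactants: 1 2-bromo-3-methylcyclopent-2-en-1-one
Product: 2 6-bromo-7-methyl-1,4-dioxaspiro[4.4]non-6-ene
Conditions: ethylene glycol, p-TsOH·H2O (cat.), benzene, reflux, Dean–Stark trap
Reagents that add atoms: ethylene glycol, OCCO
Why: Acid-catalysed ketalisation with azeotropic removal of water should mask the future C4 carbonyl as a group that is symmetric about the ring plane, the α-bromo substituent holding the double bond in place.

Step 2
Reactants: 2 6-bromo-7-methyl-1,4-dioxaspiro[4.4]non-6-ene
Product: 3 6-ethenyl-7-methyl-1,4-dioxaspiro[4.4]non-6-ene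
Conditions: vinylboronic acid pinacol ester, Pd(OAc)2 (cat.), SPhos (cat.), K3PO4, toluene/H2O, 80 °C
Reagents that add atoms: vinylboronic acid pinacol ester, C=CB1OC(C)(C)C(C)(C)O1
Why: Suzuki–Miyaura coupling, in which the electron-rich biaryl phosphine should allow oxidative addition to the hindered alkenyl bromide while the ketal is stable to the basic medium.

Step 3
Reactants: 4 methyl but-3-enoate
Product: 5 methyl 2-diazobut-3-enoate
Conditions: p-ABSA, DBU, MeCN, 0 °C; extraction into pentane, used at once as a cold solution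
Reagents that add atoms: 4-acetamidobenzenesulfonyl azide (p-ABSA), CC(=O)Nc1ccc(cc1)S(=O)(=O)N=[N+]=[N-]
Why: Regitz diazo transfer to the methylene group activated by both the ester and the alkene; the vinyldiazoacetate is kept cold and dilute because it cyclises slowly to a pyrazole.

Step 4
Reactants: 3 6-ethenyl-7-methyl-1,4-dioxaspiro[4.4]non-6-ene; 5 methyl 2-diazobut-3-enoate
Product: 7 methyl (8aR)-8a-methyl-3-oxo-1,2,3,5,8,8a-hexahydroazulene-6-carboxylate ethylene ketal, via cis-divinylcyclopropane 6 (not isolated)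
Conditions: Rh2(S-DOSP)4 (dirhodium tetrakis[(S)-N-(4-dodecylphenylsulfonyl)prolinate], 1 mol %), pentane, −40 °C to rt, slow addition of 5 (2 equiv); then toluene, 100 °C
Reagents that add atoms: none
Why: The rhodium-bound donor/acceptor vinylcarbenoid from 5 cyclopropanates the terminal vinyl group of 3 (C6=C7) with the vinyl donor cis to the cyclopentenyl group, and the resulting cis-divinylcyclopropane 6 undergoes a strain-driven Cope rearrangement through the obligatory boat transition state, breaking C6–C8 while C1–C10 forms. The closest known reaction type is the dirhodium-catalysed tandem cyclopropanation/Cope rearrangement of vinyldiazoacetates with 1,3-dienes (formal (4+3) cycloaddition), which is known to build quaternary carbons from fully substituted diene termini. The seven-membered ring is closed by a concerted (3,3)-sigmatropic shift, so that overall C7–C6–C5–C1 and C8–C9–C10 are joined in a (4+3) annulation onto the preformed cyclopentene. The only stereocentre of 7, quaternary C1, follows stereospecifically from the configuration of C6 in 6, which the chiral catalyst sets; Rh2(S-DOSP)4 is chosen on the known sense of induction of this catalyst family, and its antipode would give ent-7. The step needs site selectivity for the vinyl group over the tetrasubstituted ring alkene and the allylic or ketal C–H bonds, which the unhindered CH2 terminus secures, and pure catalyst control of the alkene face, which the ketal secures because it makes 3 achiral. The inward-pointing C1 methyl group slows the Cope stage, hence the thermal finish, and the ester left on C8 deactivates C8=C9 for step 5.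

Step 5
Reactants: 7 methyl (8aR)-8a-methyl-3-oxo-1,2,3,5,8,8a-hexahydroazulene-6-carboxylate ethylene ketal
Product: 9 methyl (3aS,4S,8aR)-4-hydroxy-8a-methyl-3-oxo-1,2,3,3a,4,5,8,8a-octahydroazulene-6-carboxylate ethylene ketal, via C6-alkylborane 8 (not isolated)
Conditions: BH3·THF (1.2 equiv), THF, 0 °C to rt; then H2O2 (30 %), aq. NaOAc, 0 °C to rt
Reagents that add atoms: borane–tetrahydrofuran, B.C1CCOC1 (boron of 8 only); hydrogen peroxide, OO
Why: Brown hydroboration–oxidation of the electron-rich C5=C6 alkene (the conjugated ester protects C8=C9), boron going to the less substituted C6 and hydrogen to C5 in a syn addition on the α face, anti to the angular C1 methyl group as in the hydroboration of Δ5-steroids, which should set H-5α (trans ring fusion) and 6α-OH together.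

Step 6
Reactants: 9 methyl (3aS,4S,8aR)-4-hydroxy-8a-methyl-3-oxo-1,2,3,3a,4,5,8,8a-octahydroazulene-6-carboxylate ethylene ketal
Product: 10 (3aS,4S,8aR)-4-hydroxy-6-(hydroxymethyl)-8a-methyl-2,3a,4,5,8,8a-hexahydroazulen-3(1H)-one ethylene ketal
Conditions: i-Bu2AlH (DIBAL-H, 4 equiv), CH2Cl2, −78 to 0 °C; aq. KNaC4H4O6 work-up
Reagents that add atoms: none
Why: 1,2-Reduction of the conjugated ester by the electrophilic aluminium hydride should give the allylic alcohol without touching ketal, alkene or any stereocentre.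

Step 7
Reactants: 10 (3aS,4S,8aR)-4-hydroxy-6-(hydroxymethyl)-8a-methyl-2,3a,4,5,8,8a-hexahydroazulen-3(1H)-one ethylene ketal
Product: 12 (3aS,4S,8aR)-4-hydroxy-6,8a-dimethyl-2,3a,4,5,8,8a-hexahydroazulen-3(1H)-one ethylene ketal, via allylic mesylate 11 (not isolated)
Conditions: MsCl (1.05 equiv), Et3N, CH2Cl2, −40 °C; then LiEt3BH (excess), THF, −40 to 0 °C
Reagents that add atoms: methanesulfonyl chloride, CS(=O)(=O)Cl (mesyl group of 11 only)
Why: Kinetically selective sulfonylation of the unhindered primary allylic hydroxyl over the crowded secondary C6 hydroxyl, then SN2 displacement by hydride, should turn the hydroxymethyl group into the C8 methyl group with the alkene left at C8=C9.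

Step 8
Reactants: 12 (3aS,4S,8aR)-4-hydroxy-6,8a-dimethyl-2,3a,4,5,8,8a-hexahydroazulen-3(1H)-one ethylene ketal
Product: 13 (3aS,4S,8aR)-4-hydroxy-6,8a-dimethyl-2,3a,4,5,8,8a-hexahydroazulen-3(1H)-one
Conditions: HCl (1 M aq.), THF, 0 °C to rt
Reagents that add atoms: water, O
Why: Acid-catalysed ketal hydrolysis, run dilute and cold so that the β-hydroxy ketone neither dehydrates nor epimerises at C5.

Step 9
Reactants: 13 (3aS,4S,8aR)-4-hydroxy-6,8a-dimethyl-2,3a,4,5,8,8a-hexahydroazulen-3(1H)-one
Product: 14 jaeschkeanadiol, (3R,3aS,4S,8aR)-6,8a-dimethyl-3-(propan-2-yl)-1,2,3,3a,4,5,8,8a-octahydroazulene-3,4-diol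
Conditions: i-PrMgCl (4 equiv), anhydrous CeCl3 (4 equiv), THF, −78 °C; aq. NH4Cl
Reagents that add atoms: isopropylmagnesium chloride, CC(C)[Mg]Cl
Why: 1,2-Addition of an organocerium reagent, which suppresses enolisation and β-hydride reduction; attack on the α face of the C4 carbonyl, anti to the angular C1 methyl group and the C5–C6 bond of the trans-fused bicycle, should give the 4β-hydroxy-4α-isopropyl carbinol.

Step 10
Reactants: 14 jaeschkeanadiol; 15 4-(benzyloxy)benzoyl chloride
Product: 16 (3R,3aS,4S,8aR)-3-hydroxy-6,8a-dimethyl-3-(propan-2-yl)-1,2,3,3a,4,5,8,8a-octahydroazulen-4-yl 4-(benzyloxy)benzoate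
Conditions: Et3N, DMAP (cat.), CH2Cl2, 0 °C to rt
Reagents that add atoms: none
Why: DMAP-catalysed acylation should take place only at the secondary C6 hydroxyl, the tertiary C4 hydroxyl being too hindered, with the phenol carried as its benzyl ether.

Step 11
Reactants: 16 (3R,3aS,4S,8aR)-3-hydroxy-6,8a-dimethyl-3-(propan-2-yl)-1,2,3,3a,4,5,8,8a-octahydroazulen-4-yl 4-(benzyloxy)benzoate
Product: 17 (3R,3aS,4S,6R,7S,8aR)-6,7-epoxy-3-hydroxy-6,8a-dimethyl-3-(propan-2-yl)decahydroazulen-4-yl 4-(benzyloxy)benzoate (8α,9α-epoxide)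
Conditions: mCPBA, NaHCO3, CH2Cl2, 0 °C
Reagents that add atoms: mCPBA, OOC(=O)c1cccc(Cl)c1
Why: Prilezhaev epoxidation of the only alkene from the α face of the chair-like cycloheptene, the β face being screened by the axial C1 methyl group and by ring carbons C1 and C6.

Step 12
Reactants: 17 (3R,3aS,4S,6R,7S,8aR)-6,7-epoxy-3-hydroxy-6,8a-dimethyl-3-(propan-2-yl)decahydroazulen-4-yl 4-(benzyloxy)benzoate
Product: 18 (3R,3aS,4S,6S,7S,8aR)-3,6,7-trihydroxy-6,8a-dimethyl-3-(propan-2-yl)decahydroazulen-4-yl 4-(benzyloxy)benzoate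
Conditions: HClO4 (cat., aq.), THF/H2O (3:1), 0 °C to rt
Reagents that add atoms: water, O
Why: Acid-catalysed anti opening of the trisubstituted epoxide by water at the tertiary C8 with inversion (attack at C9 is electronically disfavoured and blocked by the axial C1 methyl) should give 8β-OH/8α-Me and leave the 9α-oxygen, the trans ring fusion keeping the C4 hydroxyl out of reach of C8.

Step 13
Reactants: 18 (3R,3aS,4S,6S,7S,8aR)-3,6,7-trihydroxy-6,8a-dimethyl-3-(propan-2-yl)decahydroazulen-4-yl 4-(benzyloxy)benzoate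
Product: 19 (3R,3aS,4S,6S,7S,8aR)-3,6,7-trihydroxy-6,8a-dimethyl-3-(propan-2-yl)decahydroazulen-4-yl 4-hydroxybenzoate
Conditions: H2 (1 atm), Pd/C (10 %), EtOAc, rt
Reagents that add atoms: none
Why: Hydrogenolysis of the benzyl aryl ether should free the phenol; no alkene remains and the ester, diol and tertiary alcohols are inert.

Compound list
1 | 2-bromo-3-methylcyclopent-2-en-1-one | CC1=C(Br)C(=O)CC1 | starting material
2 | 6-bromo-7-methyl-1,4-dioxaspiro[4.4]non-6-ene | CC1=C(Br)C2(CC1)OCCO2 | intermediate
3 | 6-ethenyl-7-methyl-1,4-dioxaspiro[4.4]non-6-ene | C=CC1=C(C)CCC12OCCO2 | intermediate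
4 | methyl but-3-enoate | COC(=O)CC=C | starting material
5 | methyl 2-diazobut-3-enoate | COC(=O)C(=[N+]=[N-])C=C | intermediate
6 | cis-divinylcyclopropane, methyl (1S,2S)-1-ethenyl-2-(7-methyl-1,4-dioxaspiro[4.4]non-6-en-6-yl)cyclopropane-1-carboxylate (not isolated) | COC(=O)[C@]1(C=C)C[C@H]1C1=C(C)CCC12OCCO2 | intermediate
7 | methyl (8aR)-8a-methyl-3-oxo-1,2,3,5,8,8a-hexahydroazulene-6-carboxylate ethylene ketal | O1CCOC12CC[C@]3(C)CC=C(C(=O)OC)CC=C32 | intermediate
8 | C6-alkylborane of 7 (BH2 on the α face of C6, new H on the α face of C5; not isolated) | O1CCOC12CC[C@]3(C)CC=C(C(=O)OC)C[C@H](B)[C@H]32 | intermediate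
9 | methyl (3aS,4S,8aR)-4-hydroxy-8a-methyl-3-oxo-1,2,3,3a,4,5,8,8a-octahydroazulene-6-carboxylate ethylene ketal | O1CCOC12CC[C@]3(C)CC=C(C(=O)OC)C[C@H](O)[C@H]32 | intermediate
10 | (3aS,4S,8aR)-4-hydroxy-6-(hydroxymethyl)-8a-methyl-2,3a,4,5,8,8a-hexahydroazulen-3(1H)-one ethylene ketal | O1CCOC12CC[C@]3(C)CC=C(CO)C[C@H](O)[C@H]32 | intermediate
11 | primary allylic methanesulfonate of 10 (not isolated) | O1CCOC12CC[C@]3(C)CC=C(COS(C)(=O)=O)C[C@H](O)[C@H]32 | intermediate
12 | (3aS,4S,8aR)-4-hydroxy-6,8a-dimethyl-2,3a,4,5,8,8a-hexahydroazulen-3(1H)-one ethylene ketal | O1CCOC12CC[C@]3(C)CC=C(C)C[C@H](O)[C@H]32 | intermediate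
13 | (3aS,4S,8aR)-4-hydroxy-6,8a-dimethyl-2,3a,4,5,8,8a-hexahydroazulen-3(1H)-one | O=C1CC[C@]2(C)CC=C(C)C[C@H](O)[C@H]21 | intermediate
14 | jaeschkeanadiol, (3R,3aS,4S,8aR)-6,8a-dimethyl-3-(propan-2-yl)-1,2,3,3a,4,5,8,8a-octahydroazulene-3,4-diol | CC(C)[C@]1(O)CC[C@]2(C)CC=C(C)C[C@H](O)[C@H]21 | intermediate
15 | 4-(benzyloxy)benzoyl chloride | ClC(=O)c1ccc(OCc2ccccc2)cc1 | starting material
16 | (3R,3aS,4S,8aR)-3-hydroxy-6,8a-dimethyl-3-(propan-2-yl)-1,2,3,3a,4,5,8,8a-octahydroazulen-4-yl 4-(benzyloxy)benzoate | CC(C)[C@]1(O)CC[C@]2(C)CC=C(C)C[C@H](OC(=O)c3ccc(OCc4ccccc4)cc3)[C@H]21 | intermediate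
17 | (3R,3aS,4S,6R,7S,8aR)-6,7-epoxy-3-hydroxy-6,8a-dimethyl-3-(propan-2-yl)decahydroazulen-4-yl 4-(benzyloxy)benzoate | CC(C)[C@]1(O)CC[C@]2(C)C[C@@H]3O[C@]3(C)C[C@H](OC(=O)c3ccc(OCc4ccccc4)cc3)[C@H]21 | intermediate
18 | (3R,3aS,4S,6S,7S,8aR)-3,6,7-trihydroxy-6,8a-dimethyl-3-(propan-2-yl)decahydroazulen-4-yl 4-(benzyloxy)benzoate | CC(C)[C@]1(O)CC[C@]2(C)C[C@H](O)[C@@](C)(O)C[C@H](OC(=O)c3ccc(OCc4ccccc4)cc3)[C@H]21 | intermediate
19 | (3R,3aS,4S,6S,7S,8aR)-3,6,7-trihydroxy-6,8a-dimethyl-3-(propan-2-yl)decahydroazulen-4-yl 4-hydroxybenzoate | CC(C)[C@]1(O)CC[C@]2(C)C[C@H](O)[C@@](C)(O)C[C@H](OC(=O)c3ccc(O)cc3)[C@H]21 | target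

Total step count: 13. Longest linear sequence: 12 steps (from 1 to 19 through steps 1, 2 and 4–13; step 3 prepares the diazo partner).

Steps most likely to fail

Step 4. The chiral carbenoid may discriminate poorly between the two faces of the crowded vinyl group of 3, so that 7 forms with low enantiomeric purity; the Cope stage is stereospecific and cannot correct this. The fallback replaces asymmetric catalysis by resolution; it sets out from 3 and comes back at 9. Compounds 3 and 5 are combined with achiral Rh2(OAc)4 under otherwise identical conditions, which gives 7 together with its antipode ent-7 F1. Hydroboration–oxidation as in step 5 gives 9 together with ent-9 F2. Acylation of this mixture with (S)-2-methoxy-2-phenylacetic acid (DCC, DMAP, CH2Cl2) gives two diastereomeric esters, the (S)-2-methoxy-2-phenylacetate of 9 F3 and the (S)-2-methoxy-2-phenylacetate of ent-9 F4, which are separated by chromatography. Methanolysis of F3 (K2CO3, MeOH) returns 9.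

Step 9. The branched, basic isopropyl reagent may enolise or reduce the hindered cyclopentanone, or the β-alkoxy ketone may open by retro-aldol cleavage before addition. The fallback installs the group in two stages; it sets out from 13 and comes back at 14. Isopropenylmagnesium bromide with CeCl3 (THF, −78 °C), a smaller sp2 nucleophile without β-hydrogen, gives the isopropenyl carbinol F5. Hydrogenation with RhCl(PPh3)3 and H2 (benzene, rt) then saturates the 1,1-disubstituted alkene selectively and leaves the trisubstituted ring alkene, giving 14.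

Step 5. Borane may approach the β face, or both faces, of C5=C6, so that the cis-fused C5,C6-epimer forms. The fallback replaces kinetic by thermodynamic control at C5 and C6; it sets out from 7 and comes back at 12. The hydroboration is run as written and the cis-fused C5,C6-bis-epimer of 9 F6 is taken through steps 6 and 7 unchanged, via the bis-epimeric diol F7 and the bis-epimeric allylic mesylate F8, to the bis-epimer of 12 F9. Dess–Martin oxidation gives the cis-fused C6 ketone F10, and NaOMe in MeOH equilibrates C5 to the trans-fused C6 ketone F11, the arrangement expected to be favoured by analogy with angularly methylated 6-oxo steroids. Dissolving-metal reduction (Li, liquid NH3, THF, t-BuOH, −78 °C) should then give the equatorial 6α-alcohol, which is 12.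

Further compounds
F1 | step 4 | ent-7, methyl (8aS)-8a-methyl-3-oxo-1,2,3,5,8,8a-hexahydroazulene-6-carboxylate ethylene ketal | O1CCOC12CC[C@@]3(C)CC=C(C(=O)OC)CC=C32
F2 | step 4 | ent-9, methyl (3aR,4R,8aS)-4-hydroxy-8a-methyl-3-oxo-1,2,3,3a,4,5,8,8a-octahydroazulene-6-carboxylate ethylene ketal | O1CCOC12CC[C@@]3(C)CC=C(C(=O)OC)C[C@@H](O)[C@@H]32
F3 | step 4 | (S)-2-methoxy-2-phenylacetate of 9 | O1CCOC12CC[C@]3(C)CC=C(C(=O)OC)C[C@H](OC(=O)[C@@H](OC)c4ccccc4)[C@H]32
F4 | step 4 | (S)-2-methoxy-2-phenylacetate of ent-9 | O1CCOC12CC[C@@]3(C)CC=C(C(=O)OC)C[C@@H](OC(=O)[C@@H](OC)c4ccccc4)[C@@H]32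
F5 | step 9 | isopropenyl carbinol, 14 with a prop-1-en-2-yl group in place of the isopropyl group | CC(=C)[C@]1(O)CC[C@]2(C)CC=C(C)C[C@H](O)[C@H]21
F6 | step 5 | cis-fused C5,C6-bis-epimer of 9 (H-5β, 6β-OH) | O1CCOC12CC[C@]3(C)CC=C(C(=O)OC)C[C@@H](O)[C@@H]32
F7 | step 5 | cis-fused C5,C6-bis-epimer of 10 | O1CCOC12CC[C@]3(C)CC=C(CO)C[C@@H](O)[C@@H]32
F8 | step 5 | cis-fused C5,C6-bis-epimer of 11 | O1CCOC12CC[C@]3(C)CC=C(COS(C)(=O)=O)C[C@@H](O)[C@@H]32
F9 | step 5 | cis-fused C5,C6-bis-epimer of 12 | O1CCOC12CC[C@]3(C)CC=C(C)C[C@@H](O)[C@@H]32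
F10 | step 5 | cis-fused C6 ketone, 6,8a-dimethyl-1,2,3a,5,8,8a-hexahydroazulene-3,4-dione 3-(ethylene ketal) with H-5β | O1CCOC12CC[C@]3(C)CC=C(C)CC(=O)[C@@H]32
F11 | step 5 | trans-fused C6 ketone, C5 epimer of F10 with H-5α | O1CCOC12CC[C@]3(C)CC=C(C)CC(=O)[C@H]32
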